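**Retrosynthetic overview**
1. Aryl part: commercial aldehyde 1 is converted to the ketal-protected acid 5 (demethylation, catechol ketal, O-methylation, Pinnick). The benzene ring is bought, not built.
2. Carbocycle: bought as (R)-carvone 6 and never rebuilt. C7–O comes from oxirane 7, and C8a–C1 from an α'-aldol (10).
3. Key disconnection C6–O: ester 11 arises from anti opening of oxirane 10 by acid 5. This sets C6 by inversion and keeps C7.
4. C4a: the isopropenyl group is cut down to ketone 14, then triflate 15. C4a–C4 is made by Sonogashira coupling with enyne 19 (from 16 + 17) to give 20.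
5. The pyran is the only ring formed on the way, and it is formed last by 6-endo C–O cyclisation (22). Acidolysis gives 23.

Assumption: the target is the single (6S,7R) isomer drawn (C6 acyloxy and C7 hydroxy trans); 1, 6, 16 and 17 are commercial.

**Route**

Step 1
Reactants: 1 2,3,4-trimethoxy-6-methylbenzaldehyde
Product: 2 2,3,4-trihydroxy-6-methylbenzaldehyde
Conditions: BBr3 (4.5 equiv), CH2Cl2, −78 °C → rt; H2O
Reagents that add atoms: none
Why: Lewis-acid O-demethylation (BBr3 ether cleavage) removes all three methyl ethers, and the aldehyde is returned on aqueous work-up.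

Step 2
Reactants: 2 2,3,4-trihydroxy-6-methylbenzaldehyde
Product: 3 4-hydroxy-6-methyl-2,2-diphenyl-1,3-benzodioxole-5-carbaldehyde
Conditions: Ph2CCl2, Ph2O, 175 °C, 30 min
Reagents that add atoms: dichlorodiphenylmethane ClC(Cl)(c1ccccc1)c1ccccc1
Why: Catechol ketalisation takes the 3,4-diol pair because the 2-OH is held in a hydrogen bond to the aldehyde.

Step 3
Reactants: 3 4-hydroxy-6-methyl-2,2-diphenyl-1,3-benzodioxole-5-carbaldehyde
Product: 4 4-methoxy-6-methyl-2,2-diphenyl-1,3-benzodioxole-5-carbaldehyde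
Conditions: MeI, K2CO3, DMF, rt → 50 °C
Reagents that add atoms: iodomethane CI
Why: Williamson O-methylation of the one remaining phenol installs the 2-methoxy group of the target.

Step 4
Reactants: 4 4-methoxy-6-methyl-2,2-diphenyl-1,3-benzodioxole-5-carbaldehyde
Product: 5 4-methoxy-6-methyl-2,2-diphenyl-1,3-benzodioxole-5-carboxylic acid
Conditions: NaClO2, NaH2PO4, 2-methyl-2-butene, t-BuOH/H2O, rt
Reagents that add atoms: sodium chlorite [Na+].[O-]Cl=O
Why: Pinnick oxidation converts the hindered aldehyde to the acid, and the alkene scavenger keeps HOCl off the electron-rich ring.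

Step 5
Reactants: 6 (R)-(−)-carvone
Product: 7 (1R,4R,6R)-1-methyl-4-(prop-1-en-2-yl)-7-oxabicyclo[4.1.0]heptan-2-one
Conditions: 30% H2O2, NaOH (0.3 equiv), MeOH, 0 °C
Reagents that add atoms: hydrogen peroxide OO
Why: Weitz–Scheffer nucleophilic epoxidation; hydroperoxide adds axially anti to the equatorial isopropenyl group, so the oxirane oxygen (the future C7–OH, R) is set trans to it.

Step 6
Reactants: 7 (1R,4R,6R)-1-methyl-4-(prop-1-en-2-yl)-7-oxabicyclo[4.1.0]heptan-2-one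
Product: 10 (1R,3R,4R,6R)-3-[(tert-butyldimethylsilyloxy)methyl]-1-methyl-4-(prop-1-en-2-yl)-7-oxabicyclo[4.1.0]heptan-2-one, via lithium enolate 8 (not isolated), via lithium aldolate 9 (not isolated)
Conditions: LDA (1.1 equiv), THF, −78 °C; monomeric CH2O (THF solution), −78 °C; TBSOTf, −78 → 0 °C
Reagents that add atoms: formaldehyde C=O; tert-butyldimethylsilyl triflate CC(C)(C)[Si](C)(C)OS(=O)(=O)C(F)(F)F
Why: Kinetic α'-enolate aldol with formaldehyde then O-silylation; the other α-carbon is quaternary so only one enolate can form, and the new centre (anti to isopropenyl) is later made sp2.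

Step 7
Reactants: 10 (1R,3R,4R,6R)-3-[(tert-butyldimethylsilyloxy)methyl]-1-methyl-4-(prop-1-en-2-yl)-7-oxabicyclo[4.1.0]heptan-2-one; 5 4-methoxy-6-methyl-2,2-diphenyl-1,3-benzodioxole-5-carboxylic acid (1.3 equiv)
Product: 11 (1S,2R,4R,5R)-4-[(tert-butyldimethylsilyloxy)methyl]-2-hydroxy-2-methyl-3-oxo-5-(prop-1-en-2-yl)cyclohexyl 4-methoxy-6-methyl-2,2-diphenyl-1,3-benzodioxole-5-carboxylate
Conditions: Mg(NTf2)2 (10 mol %), i-Pr2NEt (20 mol %), 4 Å MS, PhMe, 50 °C
Reagents that add atoms: none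
Why: Proposed new method: a chelating Mg(II) Lewis acid binds the ketone oxygen and the oxirane oxygen in a five-membered chelate, which polarises the distal Cβ–O bond (the α-carbon is quaternary and next to C=O, so it is blocked sterically and electronically), while the catalytic ammonium carboxylate of 5 (hindered at its acyl carbon but not at oxygen) attacks the secondary β-carbon from the back in an SN2 epoxide opening, giving the C6 ester with inversion, trans to the retained tertiary OH, and proton transfer from 5 to the Mg alkoxide turns the catalyst over; the closest known reactions are the Ti(OiPr)4-mediated C3 opening of 2,3-epoxy alcohols by carboxylic acids, chelation-controlled β-opening of α,β-epoxy ketones by magnesium halides and metal-salen catalysed carboxylic acid opening of simple epoxides, none shown for an α,β-epoxy ketone with a di-ortho-substituted benzoic acid.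

Step 8
Reactants: 11 (1S,2R,4R,5R)-4-[(tert-butyldimethylsilyloxy)methyl]-2-hydroxy-2-methyl-3-oxo-5-(prop-1-en-2-yl)cyclohexyl 4-methoxy-6-methyl-2,2-diphenyl-1,3-benzodioxole-5-carboxylate
Product: 14 (1S,2R)-4-[(tert-butyldimethylsilyloxy)methyl]-2-hydroxy-2-methyl-3,5-dioxocyclohexyl 4-methoxy-6-methyl-2,2-diphenyl-1,3-benzodioxole-5-carboxylate (mostly enolised; used directly), via methoxy hydroperoxide 12 (not isolated), via TEMPO adduct 13 (not isolated)
Conditions: O3, MeOH/CH2Cl2, −78 °C (Sudan Red end point); FeSO4·7H2O (1.2 equiv), TEMPO (1.5 equiv), −78 °C → rt; mCPBA, CH2Cl2, 0 °C → rt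
Reagents that add atoms: ozone [O-][O+]=O; methanol CO; TEMPO CC1(C)CCCC(C)(C)N1[O]
Why: Oxodealkenylation (Criegee ozonolysis in methanol, Fe(II) reduction to an alkoxy radical, β-scission, TEMPO capture, peracid oxidation of the alkoxyamine) turns the isopropenyl-bearing carbon into the C4a ketone; the quaternary C7 prevents aromatisation and the two stereocentres are untouched.

Step 9
Reactants: 14 (1S,2R)-4-[(tert-butyldimethylsilyloxy)methyl]-2-hydroxy-2-methyl-3,5-dioxocyclohexyl 4-methoxy-6-methyl-2,2-diphenyl-1,3-benzodioxole-5-carboxylate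
Product: 15 (1S,6R)-4-[(tert-butyldimethylsilyloxy)methyl]-6-hydroxy-6-methyl-5-oxo-3-(trifluoromethylsulfonyloxy)cyclohex-3-en-1-yl 4-methoxy-6-methyl-2,2-diphenyl-1,3-benzodioxole-5-carboxylate
Conditions: PhNTf2 (1.1 equiv), i-Pr2NEt, DMAP (10 mol %), CH2Cl2, 0 °C → rt
Reagents that add atoms: N-phenylbis(trifluoromethanesulfonimide) O=S(=O)(N(c1ccccc1)S(=O)(=O)C(F)(F)F)C(F)(F)F
Why: Enol triflation of the vinylogous acid occurs at the oxygen remote from the quaternary carbinol (less hindered, and the other carbonyl is hydrogen-bonded to the tertiary OH), as in O-functionalisation of 4,4-disubstituted cyclohexane-1,3-diones.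

Step 10
Reactants: 16 3-(trimethylsilyl)prop-2-ynal; 17 tert-butyl 2-(triphenyl-λ5-phosphanylidene)acetate
Product: 18 tert-butyl (2E)-5-(trimethylsilyl)pent-2-en-4-ynoate
Conditions: CH2Cl2, 0 °C → rt
Reagents that add atoms: none
Why: Wittig olefination with a stabilised ylide gives the E-enoate.

Step 11
Reactants: 18 tert-butyl (2E)-5-(trimethylsilyl)pent-2-en-4-ynoate
Product: 19 tert-butyl (2E)-pent-2-en-4-ynoate
Conditions: K2CO3 (10 mol %), MeOH, 0 °C, 20 min
Reagents that add atoms: none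
Why: Base-catalysed protodesilylation of the alkynylsilane; the tert-butyl ester does not transesterify.

Step 12
Reactants: 15 (1S,6R)-4-[(tert-butyldimethylsilyloxy)methyl]-6-hydroxy-6-methyl-5-oxo-3-(trifluoromethylsulfonyloxy)cyclohex-3-en-1-yl 4-methoxy-6-methyl-2,2-diphenyl-1,3-benzodioxole-5-carboxylate; 19 tert-butyl (2E)-pent-2-en-4-ynoate (1.5 equiv)
Product: 20 (1S,6R)-3-[(3E)-5-tert-butoxy-5-oxopent-3-en-1-yn-1-yl]-4-[(tert-butyldimethylsilyloxy)methyl]-6-hydroxy-6-methyl-5-oxocyclohex-3-en-1-yl 4-methoxy-6-methyl-2,2-diphenyl-1,3-benzodioxole-5-carboxylate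
Conditions: Pd(PPh3)4 (5 mol %), CuI (10 mol %), i-Pr2NEt, THF, rt
Reagents that add atoms: none
Why: Sonogashira coupling of the β-triflyloxy enone forms C4a–C4 at room temperature with a hindered amine, which limits vinylogous elimination of the C6 ester.

Step 13
Reactants: 20 (1S,6R)-3-[(3E)-5-tert-butoxy-5-oxopent-3-en-1-yn-1-yl]-4-[(tert-butyldimethylsilyloxy)methyl]-6-hydroxy-6-methyl-5-oxocyclohex-3-en-1-yl 4-methoxy-6-methyl-2,2-diphenyl-1,3-benzodioxole-5-carboxylate
Product: 22 tert-butyl (2E)-3-[(6S,7R)-7-hydroxy-6-(4-methoxy-6-methyl-2,2-diphenyl-1,3-benzodioxole-5-carbonyloxy)-7-methyl-8-oxo-5,6,7,8-tetrahydro-1H-isochromen-3-yl]prop-2-enoate, via free alcohol 21 (not isolated)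
Conditions: HF·pyridine, pyridine, THF, 0 °C → rt; after aqueous work-up the crude alcohol with JohnPhosAu(MeCN)SbF6 (5 mol %), CH2Cl2, rt
Reagents that add atoms: none
Why: Desilylation then Au(I)-catalysed 6-endo-dig hydroalkoxylation (cycloisomerisation); the ring ketone is the stronger acceptor and makes the distal alkyne carbon electrophilic, so the primary OH closes the pyran to the extended vinylogous ester; the ketone oxygen cannot reach the alkyne.

Step 14
Reactants: 22 tert-butyl (2E)-3-[(6S,7R)-7-hydroxy-6-(4-methoxy-6-methyl-2,2-diphenyl-1,3-benzodioxole-5-carbonyloxy)-7-methyl-8-oxo-5,6,7,8-tetrahydro-1H-isochromen-3-yl]prop-2-enoate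
Product: 23 (2E)-3-[(6S,7R)-6-(3,4-dihydroxy-2-methoxy-6-methylbenzoyloxy)-7-hydroxy-7-methyl-8-oxo-5,6,7,8-tetrahydro-1H-isochromen-3-yl]prop-2-enoic acid (CNP0446308.1)
Conditions: TFA/CH2Cl2/H2O (10:10:1), anisole, 0 °C → rt
Reagents that add atoms: none
Why: Acidolysis cleaves the tert-butyl ester and hydrolyses the diphenylmethylene ketal in one operation without base, so the base-labile C6 ester and both stereocentres are kept.

**Compound list**
1 | 2,3,4-trimethoxy-6-methylbenzaldehyde | COc1cc(C)c(C=O)c(OC)c1OC | starting material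
2 | 2,3,4-trihydroxy-6-methylbenzaldehyde | Cc1cc(O)c(O)c(O)c1C=O | intermediate
3 | 4-hydroxy-6-methyl-2,2-diphenyl-1,3-benzodioxole-5-carbaldehyde | Cc1cc2OC(c3ccccc3)(c3ccccc3)Oc2c(O)c1C=O | intermediate
4 | 4-methoxy-6-methyl-2,2-diphenyl-1,3-benzodioxole-5-carbaldehyde | Cc1cc2OC(c3ccccc3)(c3ccccc3)Oc2c(OC)c1C=O | intermediate
5 | 4-methoxy-6-methyl-2,2-diphenyl-1,3-benzodioxole-5-carboxylic acid | Cc1cc2OC(c3ccccc3)(c3ccccc3)Oc2c(OC)c1C(=O)O | intermediate
6 | (R)-(−)-carvone, (5R)-2-methyl-5-(prop-1-en-2-yl)cyclohex-2-en-1-one | CC(=C)[C@@H]1CC=C(C)C(=O)C1 | starting material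
7 | (1R,4R,6R)-1-methyl-4-(prop-1-en-2-yl)-7-oxabicyclo[4.1.0]heptan-2-one (oxirane anti to isopropenyl) | CC(=C)[C@@H]1C[C@H]2O[C@@]2(C)C(=O)C1 | intermediate
8 | lithium enolate of 7 (enolised towards the CH2 carbon) | CC(=C)[C@@H]1C[C@H]2O[C@@]2(C)C([O-])=C1.[Li+] | intermediate
9 | lithium aldolate (lithium alkoxide of the 3-hydroxymethyl ketone, CH2O anti to isopropenyl) | CC(=C)[C@@H]1C[C@H]2O[C@@]2(C)C(=O)[C@H]1C[O-].[Li+] | intermediate
10 | (1R,3R,4R,6R)-3-[(tert-butyldimethylsilyloxy)methyl]-1-methyl-4-(prop-1-en-2-yl)-7-oxabicyclo[4.1.0]heptan-2-one | CC(=C)[C@@H]1C[C@H]2O[C@@]2(C)C(=O)[C@H]1CO[Si](C)(C)C(C)(C)C | intermediate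
11 | (1S,2R,4R,5R)-4-[(tert-butyldimethylsilyloxy)methyl]-2-hydroxy-2-methyl-3-oxo-5-(prop-1-en-2-yl)cyclohexyl 4-methoxy-6-methyl-2,2-diphenyl-1,3-benzodioxole-5-carboxylate | Cc1cc2OC(c3ccccc3)(c3ccccc3)Oc2c(OC)c1C(=O)O[C@H]1C[C@@H](C(C)=C)[C@H](CO[Si](C)(C)C(C)(C)C)C(=O)[C@]1(C)O | intermediate
12 | as 11 with the isopropenyl group replaced by 1-hydroperoxy-1-methoxyethyl (epimers at that carbon) | Cc1cc2OC(c3ccccc3)(c3ccccc3)Oc2c(OC)c1C(=O)O[C@H]1C[C@@H](C(C)(OC)OO)[C@H](CO[Si](C)(C)C(C)(C)C)C(=O)[C@]1(C)O | intermediate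
13 | as 11 with the isopropenyl group replaced by (2,2,6,6-tetramethylpiperidin-1-yl)oxy (epimers at that carbon) | Cc1cc2OC(c3ccccc3)(c3ccccc3)Oc2c(OC)c1C(=O)O[C@H]1CC(ON2C(C)(C)CCCC2(C)C)[C@H](CO[Si](C)(C)C(C)(C)C)C(=O)[C@]1(C)O | intermediate
14 | (1S,2R)-4-[(tert-butyldimethylsilyloxy)methyl]-2-hydroxy-2-methyl-3,5-dioxocyclohexyl 4-methoxy-6-methyl-2,2-diphenyl-1,3-benzodioxole-5-carboxylate (drawn as diketone) | Cc1cc2OC(c3ccccc3)(c3ccccc3)Oc2c(OC)c1C(=O)O[C@H]1CC(=O)C(CO[Si](C)(C)C(C)(C)C)C(=O)[C@]1(C)O | intermediate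
15 | (1S,6R)-4-[(tert-butyldimethylsilyloxy)methyl]-6-hydroxy-6-methyl-5-oxo-3-(trifluoromethylsulfonyloxy)cyclohex-3-en-1-yl 4-methoxy-6-methyl-2,2-diphenyl-1,3-benzodioxole-5-carboxylate | Cc1cc2OC(c3ccccc3)(c3ccccc3)Oc2c(OC)c1C(=O)O[C@H]1CC(OS(=O)(=O)C(F)(F)F)=C(CO[Si](C)(C)C(C)(C)C)C(=O)[C@]1(C)O | intermediate
16 | 3-(trimethylsilyl)prop-2-ynal | C[Si](C)(C)C#CC=O | starting material
17 | tert-butyl 2-(triphenyl-λ5-phosphanylidene)acetate | CC(C)(C)OC(=O)C=P(c1ccccc1)(c1ccccc1)c1ccccc1 | starting material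
18 | tert-butyl (2E)-5-(trimethylsilyl)pent-2-en-4-ynoate | C[Si](C)(C)C#C/C=C/C(=O)OC(C)(C)C | intermediate
19 | tert-butyl (2E)-pent-2-en-4-ynoate | C#C/C=C/C(=O)OC(C)(C)C | intermediate
20 | (1S,6R)-3-[(3E)-5-tert-butoxy-5-oxopent-3-en-1-yn-1-yl]-4-[(tert-butyldimethylsilyloxy)methyl]-6-hydroxy-6-methyl-5-oxocyclohex-3-en-1-yl 4-methoxy-6-methyl-2,2-diphenyl-1,3-benzodioxole-5-carboxylate | Cc1cc2OC(c3ccccc3)(c3ccccc3)Oc2c(OC)c1C(=O)O[C@H]1CC(C#C/C=C/C(=O)OC(C)(C)C)=C(CO[Si](C)(C)C(C)(C)C)C(=O)[C@]1(C)O | intermediate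
21 | as 20 with the silyl ether replaced by free hydroxymethyl | Cc1cc2OC(c3ccccc3)(c3ccccc3)Oc2c(OC)c1C(=O)O[C@H]1CC(C#C/C=C/C(=O)OC(C)(C)C)=C(CO)C(=O)[C@]1(C)O | intermediate
22 | tert-butyl (2E)-3-[(6S,7R)-7-hydroxy-6-(4-methoxy-6-methyl-2,2-diphenyl-1,3-benzodioxole-5-carbonyloxy)-7-methyl-8-oxo-5,6,7,8-tetrahydro-1H-isochromen-3-yl]prop-2-enoate | Cc1cc2OC(c3ccccc3)(c3ccccc3)Oc2c(OC)c1C(=O)O[C@H]1CC2=C(COC(/C=C/C(=O)OC(C)(C)C)=C2)C(=O)[C@]1(C)O | intermediate
23 | (2E)-3-[(6S,7R)-6-(3,4-dihydroxy-2-methoxy-6-methylbenzoyloxy)-7-hydroxy-7-methyl-8-oxo-5,6,7,8-tetrahydro-1H-isochromen-3-yl]prop-2-enoic acid | COc1c(O)c(O)cc(C)c1C(=O)O[C@H]1CC2=C(COC(/C=C/C(=O)O)=C2)C(=O)[C@]1(C)O | target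

**Totals and risks**
Total step count: 14. Longest linear sequence: 10 (steps 1–4, then 7, 8, 9, 12, 13, 14); from carvone it is 8.

Three steps most likely to fail:

Step 7 (the proposed new epoxide opening). The risks are Lewis-acid rearrangement of the epoxy ketone (acyl shift) and slow attack by the hindered acid. Fallback with known chemistry, setting out from 10 and returning at 11: Luche reduction of 10 (NaBH4, CeCl3·7H2O, MeOH, −78 °C) gives cis-epoxy alcohol F1. The established Ti(OiPr)4-mediated opening of 2,3-epoxy alcohols by carboxylic acids, run with 5 in CH2Cl2, attacks C3 with inversion and gives diol monoester F2. Dess–Martin oxidation of the only secondary carbinol then gives 11.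

Step 8 (oxodealkenylation). The risks are ozone attack on the electron-rich benzoate and loss of material in the radical stage. Fallback setting out from 11 and returning at 14: ozonolysis with PPh3 work-up gives methyl ketone F3. Baeyer–Villiger oxidation (CF3CO3H, Na2HPO4) gives acetate F4 with retention. Lipase (CAL-B) methanolysis under neutral conditions, chosen to avoid β-elimination, gives alcohol F5. Dess–Martin oxidation gives 14.

Step 13 (6-endo cyclisation). The acrylate on the alkyne could steer the alcohol to the 5-exo mode. Fallback setting out from 15 and returning at 23: Sonogashira coupling of 15 with commercial (E)-pent-2-en-4-yn-1-ol gives ynenone alcohol F6, whose alkyne is polarised by the enone alone. HF·pyridine then Au(I) gives isochromenone alcohol F7. MnO2 gives enal F8, and Pinnick oxidation gives acid F9. TFA/H2O removes the ketal to give 23.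

**Further compounds**
F1 | step 7 | (1S,2S,3R,4R,6R)-3-[(tert-butyldimethylsilyloxy)methyl]-1-methyl-4-(prop-1-en-2-yl)-7-oxabicyclo[4.1.0]heptan-2-ol (OH cis to the oxirane) | CC(=C)[C@@H]1C[C@H]2O[C@@]2(C)[C@@H](O)[C@H]1CO[Si](C)(C)C(C)(C)C
F2 | step 7 | as 11 with the ring ketone reduced to the secondary alcohol (2,3-diol 1-ester) | Cc1cc2OC(c3ccccc3)(c3ccccc3)Oc2c(OC)c1C(=O)O[C@H]1C[C@@H](C(C)=C)[C@H](CO[Si](C)(C)C(C)(C)C)[C@H](O)[C@]1(C)O
F3 | step 8 | as 11 with the isopropenyl group replaced by acetyl | Cc1cc2OC(c3ccccc3)(c3ccccc3)Oc2c(OC)c1C(=O)O[C@H]1C[C@@H](C(C)=O)[C@H](CO[Si](C)(C)C(C)(C)C)C(=O)[C@]1(C)O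
F4 | step 8 | as 11 with the isopropenyl group replaced by acetoxy (retention) | Cc1cc2OC(c3ccccc3)(c3ccccc3)Oc2c(OC)c1C(=O)O[C@H]1C[C@@H](OC(C)=O)[C@H](CO[Si](C)(C)C(C)(C)C)C(=O)[C@]1(C)O
F5 | step 8 | as 11 with the isopropenyl group replaced by hydroxy | Cc1cc2OC(c3ccccc3)(c3ccccc3)Oc2c(OC)c1C(=O)O[C@H]1C[C@@H](O)[C@H](CO[Si](C)(C)C(C)(C)C)C(=O)[C@]1(C)O
F6 | step 13 | as 20 with the tert-butyl ester terminus replaced by CH2OH, (3E)-5-hydroxypent-3-en-1-yn-1-yl side chain | Cc1cc2OC(c3ccccc3)(c3ccccc3)Oc2c(OC)c1C(=O)O[C@H]1CC(C#C/C=C/CO)=C(CO[Si](C)(C)C(C)(C)C)C(=O)[C@]1(C)O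
F7 | step 13 | as 22 with the acrylate replaced by (E)-3-hydroxyprop-1-enyl | Cc1cc2OC(c3ccccc3)(c3ccccc3)Oc2c(OC)c1C(=O)O[C@H]1CC2=C(COC(/C=C/CO)=C2)C(=O)[C@]1(C)O
F8 | step 13 | as 22 with the acrylate replaced by (E)-3-oxoprop-1-enyl | Cc1cc2OC(c3ccccc3)(c3ccccc3)Oc2c(OC)c1C(=O)O[C@H]1CC2=C(COC(/C=C/C=O)=C2)C(=O)[C@]1(C)O
F9 | step 13 | free acrylic acid corresponding to 22 (ketal still in place) | Cc1cc2OC(c3ccccc3)(c3ccccc3)Oc2c(OC)c1C(=O)O[C@H]1CC2=C(COC(/C=C/C(=O)O)=C2)C(=O)[C@]1(C)O
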